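The earlier runs and the new flask were computed on assumed constants, noise included.

The constants of this chemistry are not given, so I want a ratio in which they cancel.

| setting | Thursday's | Sunday's | midnight | dusk |
|---|---|---|---|---|
| substrate | 20 mM (fed, over 2.0 min) | 20 mM (fed, over 2.0 min) | 20 mM (fed, over 2.0 min) | 20 mM (fed, over 2.0 min) |
| coupling partner | 1.2 equiv | 1.2 equiv | 1.20 equiv | 1.20 equiv |
| free catalyst | 1 mol% | 1 mol% | 1 mol% | 1 mol% |
| impurity | 78 µM | 170 µM | 150 µM | 54 µM |
| temperature | 8 °C | 24 °C |  |  |
| remark | run made earlier; the fed solution adds 1.0 times the starting volume | run made earlier; the fed solution adds 1.0 times the starting volume | at 0 °C throughout; the fed solution adds 1.0 times the starting volume | at 0 °C until 2.0 min, from then on at 30 °C; the fed solution adds 1.0 times the starting volume |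
| time |  |  | 15 min | 15 min |

| Thursday's: time / min | Thursday's: target / % | Sunday's: time / min | Sunday's: target / % |
|---|---|---|---|
| 0.417 | 1.0 | 0.167 | 0.8 |
| 1.00 | 2.5 | 0.333 | 0.2 |
| 2.00 | 5.6 | 0.667 | 2.0 |
| 3.00 | 10.9 | 1.00 | 4.5 |
| 5.00 | 18.9 | 1.50 | 5.6 |
| 6.00 | 23.8 | 2.00 | 8.5 |
| 8.00 | 31.5 | 2.50 | 9.7 |

(scatter of a reading: 0.5 percentage points)

- amounts are per litre of the starting volume; all of the dose is in the solution fed
- percentages count the whole charge, also what has not yet gone in

- the winner by amount of target, in percent of the substrate charged; "neither" if no more than 2 percentage points parts them (midnight / dusk / neither)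
- how much target is there at the end, in percent of the substrate charged: midnight
- how much target is there at the end, in percent of the substrate charged: dusk

1. I suppose that the impurity removes catalyst one for one, and at once. I define the spare share as the fraction of the catalyst charge left after subtracting the impurity charge: 73.0% for dusk and 25.0% for midnight. Thursday's run has 61.0% and Sunday's run 15.0%.

2. At 2.00 min, Thursday's run holds 5.6% of target and Sunday's run 8.5%. Both were read at the same moment, so their ratio is a ratio of rates and time drops out. Dividing it by the ratio of spare shares gives a factor of 6.17 per unit of spare catalyst, for going from 8 °C to 24 °C. Each reading carries 0.5 percentage points, so this factor is a reading too.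

3. I let the logarithm of the rate run straight with temperature. Going from 0 °C to 30 °C then gives a factor of 30.3.

4. Now I turn the question round. After 2.0 min, midnight and dusk run for the same time, so while substrate lasts, the ratio of their rates is the ratio of what they make. Midnight comes within 2 points of dusk in one of two ways: that ratio stands near 1, or both flasks finish. Multiplying the temperature factor by the ratio of spare shares gives 88.6, far more than 1. Thursday's 31.5% at 8.00 min, scaled by spare share, temperature and time, gives midnight about 9.74% at 15 min, less than the whole charge, so by my reckoning midnight does not finish. I commit to dusk.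

The forecast also names dusk, with 9.5% for midnight and 98% for dusk, on the ground that the free catalyst “appears to be titrated by the impurity”. The flask gives midnight 16.0% and dusk 99.8%.

    substrate + free catalyst → catalyst intermediate A (k = 880 L mol⁻¹ min⁻¹, Ea = 48.0 kJ mol⁻¹)
    free catalyst + impurity → spent catalyst (k = 12000 L mol⁻¹ min⁻¹, Ea = 44.0 kJ mol⁻¹)
    catalyst intermediate B → free catalyst + target (k = 5.20 min⁻¹, Ea = 79.0 kJ mol⁻¹)
    coupling partner + catalyst intermediate A → catalyst intermediate B (k = 38000 L mol⁻¹ min⁻¹, Ea = 40.0 kJ mol⁻¹)
    (constants at 0 °C)

At 15.0 min, dusk holds spent catalyst at 27.0% and impurity at 0%, and its free catalyst at 72.9% stands close to the spare share of 73.0%. The neighbouring flask is dusk with 0.300 equiv of coupling partner. Its impurity and catalyst charges are unchanged, so I reckon the same spare share of 73.0%. At 15.0 min, it holds spent catalyst at 26.9% and catalyst intermediate A at 73.1%, with free catalyst at 0%. Coupling partner, here the limiting reagent, stands at 0%, substrate at 69.3% and target at 30.0%.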